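## Structural features

The target is a daucane-type sesquiterpenoid ester. A cyclopentane (C1–C5) is fused through the C1–C5 bond to a seven-membered ring (C5–C6–C7–C8–C9–C10–C1). C1 is the quaternary, methyl-bearing fusion carbon; C4 carries the tertiary hydroxyl and the isopropyl group; C6 carries the 4-hydroxybenzoyloxy group; C8–C9 is the epoxide, with a methyl on C8 (azulene positions 8a, 3, 4, 6 and 7 in the systematic names below). There are six stereocentres; C4, C5 and C6 are contiguous and C1 adjoins C5. The ring fusion is cis: the C1–C10 bond, the C5–C6 bond and the C4 hydroxyl lie on one face of the five-membered ring, and the C1 methyl, the C5 hydrogen and the isopropyl group on the other. The C6 oxygen is syn to the C4 hydroxyl, and the epoxide oxygen lies on the opposite face of the seven-membered ring. The fragile groups are the trisubstituted epoxide (acid-labile, with the C4 hydroxyl placed to open it across the ring), the aryl ester and free phenol (base), and, at any stage with a C6 ketone, the tertiary aldol unit and the C7 methylene between the carbonyl and the C8=C9 alkene. The real difficulty is the quaternary C1 beside the ring fusion together with the C4/C5/C6 triad, in which the C5 hydrogen must end trans to the tertiary hydroxyl. The key step exploits two facts: at the ketone level C1 is the β-carbon of a C1=C5–C6=O enone, and C10–C9=C8(CH3) is an allyl unit. An allylsilane with silicon on C8 can therefore bond through C10 to C1 and leave the alkene at C8=C9, where the epoxide is needed. The five-membered ring with the C1 methyl, C6 and the isopropyl-bearing C4 maps onto the cyclopentenecarbaldehyde obtained by ring contraction of limonene.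

## Logic of the disconnections

**25 ⇒ 24 ⇒ 23.** No skeletal bond is cut. The phenol O–H is exchanged for an O–Si bond and the two epoxide C–O bonds (C8–O, C9–O) are removed. The most acid-sensitive group is thus made last, and the phenol stays masked through acylation and oxidation. The forward steps demand peracid attack on the convex face of 23 and a desilylation that spares ester and epoxide.

**23 ⇒ 21 + 22.** The ester C–O bond at C6 is cut. This separates the aromatic acid from the terpenoid diol and is the only convergent junction of the endgame. The acylation has to distinguish the secondary C6 hydroxyl from the tertiary C4 hydroxyl.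

**21 ⇒ 19.** The C6–H bond is removed (alcohol to ketone). The C6 carbonyl is the functional handle for everything upstream. The hydride must arrive on the face that gives the 1,3-syn diol.

**19 ⇒ 18 ⇒ 17 ⇒ 16.** The C5–H bond, then the C4–O and C5–O bonds of an epoxide, then the C6–H bond are removed in turn. A β-hydroxy ketone with C5–H trans to the C4 oxygen is the semipinacol product of a syn 2,3-epoxy alcohol. The C4 oxygen then comes from a hydroxyl-directed epoxidation and the C5 hydrogen from a stereospecific 1,2-shift. Neither centre relies on the weak facial bias of the C1 substituents or on the face of an enolate protonation, which would have to occur on the more hindered side to give the cis fusion. The gain is the loss of the C4 and C5 stereocentres, back to a planar enone. The forward steps demand a reagent-controlled carbinol in 17, epoxidation of the allylic alkene only, and ionisation at C5–O with hydrogen (not C7) migration.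

**16 ⇒ 15.** The C4=C5 unsaturation is removed. Dehydrogenation needs the enol derivative regiospecifically at C5. A free C6 ketone with the C8=C9 alkene in place would enolise toward the doubly activated C7, so the enol ether has to come directly from the ring-forming step. The forward step must achieve β-hydride elimination at a fully substituted carbon.

**15 ⇒ 14 (key).** The C1–C10 bond is cut. The seven-membered ring and the quaternary stereocentre disappear together, leaving a monocyclic enone with one stereocentre and a tertiary allylsilane. The forward step demands closure onto a fully substituted β-carbon anti to the isopropyl group, reaction of the allylsilane at its CH2 terminus, and retention of the enolate as a silyl enol ether.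

**14 ⇒ 13 ⇒ 11 + 12.** The C6 oxidation level is lowered, then the C8–Si bond is cut with allylic transposition. The tertiary allylsilane is the SN2′ product of a primary allylic phosphate. Keeping C6 as an alcohol during this basic step avoids a β,γ-unsaturated ketone carrying an allylic leaving group, which would be prone to 1,4-elimination. The forward steps demand γ-selectivity at a fully substituted carbon and an oxidation that leaves the allylsilane intact.

**11 ⇒ 10 ⇒ 8 ⇒ 5 + 6.** The O–P bond, then the C8–CH3 and C9–C10 bonds, then the C6–C7 bond are cut. An (E)-trisubstituted allylic alcohol is the product of syn methylmetallation and hydroxymethylation of a terminal alkyne, and the alkyne arrives by propargylation of the aldehyde. The chain shrinks to a three-carbon unit and an aldehyde. The forward steps demand methyl delivery to the internal alkyne carbon and 1,2-addition to a hindered enal.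

**5 ⇒ 4 ⇒ 2 ⇒ 1.** The C1=C5 bond is cut (aldol condensation retron), C1 is reconnected to C6 as a cyclohexene double bond, and the isopropyl group is traced to an isopropenyl group. The cyclopentene with all its carbons and the C4 stereocentre is a ring-contracted p-menthene. Compound 1 must be the (R)-enantiomer: its stereocentre becomes C4 of 14 and, through anti addition in step 9, fixes C1 of 25. The forward steps demand an aldehyde-enamine (not ketone-enolate) aldol and hydrogenation of the 1,1-disubstituted alkene only.

## Other disconnections considered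

**Alternative 1:** The cut removes C1–C5 and C7–C8 at once, so both rings come from the acyclic epoxy enol silane A1, triethyl({1-[(2S,3R)-3-[(3Z,5E)-3-methylhepta-3,5-dien-1-yl]-3-(propan-2-yl)oxiran-2-yl]ethenyl}oxy)silane.
- *Forward step:* catalytic TESOTf would ionise the epoxide at C5. The 2-silyloxyallyl cation over C5–C6–C7 would be captured by the tethered diene in a (4+3) cycloaddition to give A2, (3R,3aR,6R,8aS)-6,8a-dimethyl-3-(propan-2-yl)-3-[(triethylsilyl)oxy]-2,3,3a,5,6,8a-hexahydroazulen-4(1H)-one.
- *In favour:* two C–C bonds, both rings and the C1 and C5 stereocentres form in one catalytic step, and the C4 oxygen is present from the start, already protected. On bonds per step and on the handling of C4 this plan is the better one. Like step 9 it runs on silyl transfer without a stoichiometric metal, on which the two are equal.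
- *Against, here:* A2 has its ring alkene at C9=C10 and a C8 methine, whereas the epoxide needs C8=C9. Moving the alkene by one position means isomerising toward the C6 carbonyl without continuing into conjugation at C7=C8, which is hard to stop.
- *Comparison:* structurally, A1 needs a geometrically pure diene with the tether on the inside of a trisubstituted terminus and an enantioenriched epoxide; the chosen plan fixes the alkene by the position of silicon. Mechanistically, the one surviving stereocentre (C4) would have to control both facial and endo/exo selectivity of a cationic cycloaddition onto a fully substituted terminus. In step economy the route to the bicycle should be comparable or slightly shorter, but the saving is spent again on the alkene transposition.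

**Alternative 2:** The cut removes the C1–CH3 bond and the C4–C5 bond, opening the cyclopentane to the cycloheptadienone A3, 6-methyl-3-(4-methyl-3-oxopentyl)cyclohepta-2,5-dien-1-one.
- *Forward step:* AlMe3 with CuTC (copper thiophene-2-carboxylate, monovalent copper) and a chiral phosphoramidite would add methyl to C1. The C5 aluminium enolate would then close onto the tethered isopropyl ketone to give A4, (3R,3aR,8aS)-3-hydroxy-6,8a-dimethyl-3-(propan-2-yl)-2,3,3a,5,8,8a-hexahydroazulen-4(1H)-one, which is identical with 19.
- *In favour:* the absolute configuration comes from a catalyst and either enantiomer is accessible. C1, C4 and C5 are set in one flask, and a chelated aldol closure places the C4 oxygen cis to C6, as required. It reaches 19 without steps 10–13, so in step and redox economy it is the better plan.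
- *Against, here:* A3 is a skipped dienone whose C7 and C10 methylenes are both activated, so drift into full conjugation is to be expected under Lewis-acidic or basic conditions. AlMe3 can also add to the side-chain ketone, methyl addition to a β-substituted seven-ring enone is less well served than the six-ring case, and the tertiary aluminium aldolate can revert and scramble C4 and C5.
- *Comparison:* the endgame from 19 is the same (equal). The chosen plan takes the C1 configuration from the chiral pool and sets C4 and C5 by intramolecular oxygen and hydrogen transfer, at the price of four more steps.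

**Alternative 3:** The cut removes C1–C10 and C4–C5 from the acyclic A5, (2E,6E)-farnesyl diphosphate.
- *Forward step:* a class one sesquiterpene cyclase with its three Mg2+ ions would ionise the diphosphate, fold the chain so that both ring bonds form, and after a hydride shift capture water at C4. The product would be A6, (3R,3aR,8aS)-6,8a-dimethyl-3-(propan-2-yl)-1,2,3,3a,4,5,8,8a-octahydroazulen-3-ol.
- *In favour:* one step from a primary metabolite would give both rings, three stereocentres, the C8=C9 alkene and the C4 hydroxyl without protecting groups. In step economy it is clearly the better plan.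
- *Against, here:* cyclases for this skeleton make the stereochemical series of the natural daucanes, so the cis-fused A6 with this absolute configuration would need enzyme discovery or engineering. A6 also lacks the C6 oxygen. C6 is an unactivated methylene next to the allylic C7, so chemical oxidation would go elsewhere and a second, engineered hydroxylase would be needed.
- *Comparison:* the chosen plan carries the C6 oxygen as the carbonyl that drives its key step and uses ionic mechanisms whose selectivity can be argued on paper. The endgame (acylation, epoxidation, deprotection) would be the same (equal).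

Key step: step 9

Remark: the target is taken with the cis ring fusion encoded in its SMILES (C5–H and the C1 methyl on one face, C5–H trans to the C4 hydroxyl), and 22 is taken as a purchasable reagent (otherwise one flask from 4-hydroxybenzoic acid, TBSCl and imidazole with hydrolysis of the silyl ester).

## Route

Step 1
Reactants: 1 (R)-limonene, (4R)-1-methyl-4-(prop-1-en-2-yl)cyclohex-1-ene
Product: 2 (4R)-1-methyl-4-(propan-2-yl)cyclohex-1-ene
Conditions: H2 (1 atm), RhCl(PPh3)3 (1 mol %), benzene–EtOH, rt
Reagents that add atoms: none
Why: Chemoselective homogeneous hydrogenation: RhCl(PPh3)3 reduces the 1,1-disubstituted isopropenyl alkene much faster than the trisubstituted ring alkene, and the stereocentre is not touched.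

Step 2
Reactants: 2 (4R)-1-methyl-4-(propan-2-yl)cyclohex-1-ene
Product: 4 (3R)-6-oxo-3-(propan-2-yl)heptanal, via the secondary ozonide 3 (not isolated)
Conditions: O3, CH2Cl2, −78 °C; then Me2S, −78 °C → rt
Reagents that add atoms: ozone, [O-][O+]=O
Why: Ozonolysis of the only alkene with reductive work-up of the ozonide opens the ring to the 1,6-keto aldehyde; the stereocentre is β to the aldehyde and cannot epimerise.

Step 3
Reactants: 4 (3R)-6-oxo-3-(propan-2-yl)heptanal
Product: 5 (5S)-2-methyl-5-(propan-2-yl)cyclopent-1-ene-1-carbaldehyde
Conditions: piperidine (0.2 equiv), AcOH (0.2 equiv), benzene, reflux, Dean–Stark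
Reagents that add atoms: none
Why: Amine-catalysed intramolecular aldol condensation: the enamine of the aldehyde attacks the methyl ketone and dehydration gives the tetrasubstituted enal, so the ring is contracted with the isopropyl stereocentre unchanged.

Step 4
Reactants: 5 (5S)-2-methyl-5-(propan-2-yl)cyclopent-1-ene-1-carbaldehyde; 6 3-bromoprop-1-yne
Product: 8 1-[(5S)-2-methyl-5-(propan-2-yl)cyclopent-1-en-1-yl]but-3-yn-1-ol, via bromo(propa-1,2-dien-1-yl)zinc 7 (not isolated)
Conditions: Zn, THF, 0 °C → rt; aq. NH4Cl
Reagents that add atoms: none
Why: Barbier propargylation: the allenylzinc bromide formed in the flask adds 1,2 to the aldehyde through a cyclic SE2′ transition state to give the homopropargylic alcohol; the carbinol configuration is irrelevant because C6 is oxidised in step 8.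

Step 5
Reactants: 8 1-[(5S)-2-methyl-5-(propan-2-yl)cyclopent-1-en-1-yl]but-3-yn-1-ol
Product: 10 (2E)-3-methyl-5-[(5S)-2-methyl-5-(propan-2-yl)cyclopent-1-en-1-yl]pent-2-ene-1,5-diol, via the (E)-alkenyldimethylalane 9 (not isolated)
Conditions: AlMe3 (3.5 equiv), Cp2ZrCl2 (0.25 equiv), CH2Cl2, 0 °C → rt; excess AlMe3 removed; n-BuLi (1.1 equiv), THF, −78 °C; (CH2O)n, −78 °C → rt; aq. NH4Cl
Reagents that add atoms: trimethylaluminium, C[Al](C)C; formaldehyde (as paraformaldehyde), C=O
Why: Negishi carboalumination adds methyl and aluminium syn across the terminal alkyne with methyl on the internal carbon, and the alkenylalanate is hydroxymethylated with retention, which fixes the (E)-trisubstituted alkene; the hydroxyl is carried as its aluminium alkoxide and the tetrasubstituted ring alkene does not react.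

Step 6
Reactants: 10 (2E)-3-methyl-5-[(5S)-2-methyl-5-(propan-2-yl)cyclopent-1-en-1-yl]pent-2-ene-1,5-diol
Product: 11 diethyl (2E)-5-hydroxy-3-methyl-5-[(5S)-2-methyl-5-(propan-2-yl)cyclopent-1-en-1-yl]pent-2-en-1-yl phosphate
Conditions: ClP(O)(OEt)2 (1.05 equiv), pyridine, CH2Cl2, −20 → 0 °C
Reagents that add atoms: diethyl chlorophosphate, CCOP(Cl)(=O)OCC
Why: Phosphorylation should go to the unhindered primary allylic hydroxyl; the secondary carbinol flanked by the tetrasubstituted cyclopentene stays free.

Step 7
Reactants: 11 diethyl (2E)-5-hydroxy-3-methyl-5-[(5S)-2-methyl-5-(propan-2-yl)cyclopent-1-en-1-yl]pent-2-en-1-yl phosphate; 12 2-[dimethyl(phenyl)silyl]-4,4,5,5-tetramethyl-1,3,2-dioxaborolane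
Product: 13 3-[dimethyl(phenyl)silyl]-3-methyl-1-[(5S)-2-methyl-5-(propan-2-yl)cyclopent-1-en-1-yl]pent-4-en-1-ol
Conditions: CuCl (5 mol %), IMes·HCl (6 mol %), NaOH (1.6 equiv), THF, rt
Reagents that add atoms: none
Why: Copper-catalysed allylic substitution with a Si–B reagent: the silylcopper species attacks the γ-carbon (SN2′), giving the tertiary allylsilane with a terminal vinyl group; both epimers at the silyl carbon are acceptable because that centre becomes trigonal in step 9, and the (E) geometry keeps the free alkoxide away from the phosphate-bearing carbon.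

Step 8
Reactants: 13 3-[dimethyl(phenyl)silyl]-3-methyl-1-[(5S)-2-methyl-5-(propan-2-yl)cyclopent-1-en-1-yl]pent-4-en-1-ol
Product: 14 3-[dimethyl(phenyl)silyl]-3-methyl-1-[(5S)-2-methyl-5-(propan-2-yl)cyclopent-1-en-1-yl]pent-4-en-1-one
Conditions: Dess–Martin periodinane (1.3 equiv), NaHCO3, CH2Cl2, 0 °C → rt
Reagents that add atoms: none
Why: Dess–Martin oxidation of the secondary allylic alcohol under buffered conditions that leave the acid-labile allylsilane intact; the carbinol epimers converge on the enone, which remains a pair of epimers at the silyl carbon.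

Step 9
Reactants: 14 3-[dimethyl(phenyl)silyl]-3-methyl-1-[(5S)-2-methyl-5-(propan-2-yl)cyclopent-1-en-1-yl]pent-4-en-1-one
Product: 15 {[(3S,8aS)-6,8a-dimethyl-3-(propan-2-yl)-1,2,3,5,8,8a-hexahydroazulen-4-yl]oxy}(dimethyl)phenylsilane
Conditions: PhMe2SiNTf2 (10 mol %, made in the flask from PhMe2SiCl and AgNTf2), 2,6-di-tert-butyl-4-methylpyridine (20 mol %), CH2Cl2, −78 → −40 °C; Et3N quench
Reagents that add atoms: none
Why: The silyl Lewis acid binds the C6 carbonyl oxygen and makes C1 electrophilic; the CH2 terminus C10 of the allylsilane attacks C1, the positive charge that builds up at C9 is stabilised by hyperconjugation with the C8–Si bond, and loss of the silyl group leaves the C8=C9 alkene. The released PhMe2Si+ is taken up by the next carbonyl oxygen, so the catalyst should turn over and the product is the silyl enol ether 15 with the enol double bond fixed at C5=C6; hydrolysis of 15 would give the C6 ketone of this hexahydroazulenone, which is deliberately not released because its C7 methylene would dominate any later enolisation. The closest known reaction type is the Hosomi–Sakurai conjugate allylation of enones under silyl triflimide catalysis, together with Lewis-acid-promoted intramolecular allylsilane additions that close seven-membered rings onto β,β-disubstituted enones. The seven-membered ring closes in a 7-endo-trig mode with respect to the C1=C5 double bond, with the allyl unit inside the new ring; the competing 1,2-addition of C10 to C6 would need a five-membered transition state with an endocyclic allyl π system and is stereoelectronically poor. The new quaternary stereocentre C1 is controlled by the isopropyl group on C4, the only stereocentre of 14: the tether should fold over the ring face away from it, so C10 bonds anti to the isopropyl group and the C1 methyl ends on the isopropyl side. The configuration at C8 is lost, so both epimers of 14 converge, and C5 is left trigonal on purpose because it is set in step 13. The step needs reaction at the γ-terminus of the allylsilane (secured by the β-silicon effect and the unhindered CH2 group), 1,4- over 1,2-addition (secured by ring size), and no protodesilylation (secured by the hindered pyridine base and the low temperature).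

Step 10
Reactants: 15 {[(3S,8aS)-6,8a-dimethyl-3-(propan-2-yl)-1,2,3,5,8,8a-hexahydroazulen-4-yl]oxy}(dimethyl)phenylsilane
Product: 16 (8aS)-6,8a-dimethyl-3-(propan-2-yl)-1,2,8,8a-tetrahydroazulen-4(5H)-one
Conditions: Pd(OAc)2 (1.1 equiv), MeCN, rt → 40 °C
Reagents that add atoms: none
Why: Saegusa–Ito oxidation: the regiodefined silyl enol ether is converted into a divalent palladium enolate bound at C5, whose only β-hydrogen is on C4, so β-hydride elimination should give the C4=C5 enone; the C4 stereocentre is erased and C1 is untouched.

Step 11
Reactants: 16 (8aS)-6,8a-dimethyl-3-(propan-2-yl)-1,2,8,8a-tetrahydroazulen-4(5H)-one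
Product: 17 (4R,8aS)-6,8a-dimethyl-3-(propan-2-yl)-1,2,4,5,8,8a-hexahydroazulen-4-ol
Conditions: (S)-2-methyl-CBS-oxazaborolidine (0.2 equiv), catecholborane (1.5 equiv), toluene, −78 °C; MeOH, then aq. NaOH wash
Reagents that add atoms: none
Why: Corey–Bakshi–Shibata reduction: the (S)-catalyst treats the tetrasubstituted alkenyl carbon C5 as the large group and C7 as the small one, so hydride delivery should give the (R)-carbinol at C6 with its hydroxyl on the face of the C1–C10 bond, opposite the C1 methyl; catecholborane at −78 °C leaves the C8=C9 alkene alone.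

Step 12
Reactants: 17 (4R,8aS)-6,8a-dimethyl-3-(propan-2-yl)-1,2,4,5,8,8a-hexahydroazulen-4-ol
Product: 18 (3R,3aS,4R,8aS)-3,3a-epoxy-6,8a-dimethyl-3-(propan-2-yl)-1,2,3,3a,4,5,8,8a-octahydroazulen-4-ol
Conditions: VO(acac)2 (5 mol %), t-BuOOH (1.3 equiv, in decane), CH2Cl2, 0 °C
Reagents that add atoms: tert-butyl hydroperoxide, CC(C)(C)OO
Why: Hydroxyl-directed epoxidation: the vanadate ester of the C6 hydroxyl delivers oxygen to the tetrasubstituted C4=C5 alkene on the face that carries the hydroxyl, which puts the C4–O and C5–O bonds opposite the C1 methyl; the allylic alkene should react much faster than the homoallylic C8=C9 alkene.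

Step 13
Reactants: 18 (3R,3aS,4R,8aS)-3,3a-epoxy-6,8a-dimethyl-3-(propan-2-yl)-1,2,3,3a,4,5,8,8a-octahydroazulen-4-ol
Product: 19 (3R,3aR,8aS)-3-hydroxy-6,8a-dimethyl-3-(propan-2-yl)-2,3,3a,5,8,8a-hexahydroazulen-4(1H)-one
Conditions: BF3·OEt2 (0.2 equiv), CH2Cl2, −78 °C; Et3N, then aq. NaHCO3
Reagents that add atoms: none
Why: Semipinacol rearrangement of a 2,3-epoxy alcohol: with the epoxide oxygen bound to boron, the C5–O bond breaks while the C6 hydrogen, which lies anti-periplanar to it in the syn epoxy alcohol, shifts to C5 with inversion, so C5–H ends trans to the C4 oxygen (cis ring fusion), C4 keeps its oxygen and C6 becomes the ketone. The push from the carbinol oxygen should favour this path over ionisation at C4, and no base is present that could move the C8=C9 alkene.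

Step 14
Reactants: 19 (3R,3aR,8aS)-3-hydroxy-6,8a-dimethyl-3-(propan-2-yl)-2,3,3a,5,8,8a-hexahydroazulen-4(1H)-one
Product: 21 (3R,3aS,4R,8aS)-6,8a-dimethyl-3-(propan-2-yl)-1,2,3,3a,4,5,8,8a-octahydroazulene-3,4-diol, via the diethylboron chelate 20 (not isolated)
Conditions: Et2BOMe (1.2 equiv), THF–MeOH 4:1, −78 °C; NaBH4 (1.5 equiv), −78 °C; AcOH, MeOH co-evaporation
Reagents that add atoms: none
Why: Narasaka–Prasad reduction: the boron chelate between the C4 oxygen and the C6 carbonyl, possible because both sit on the concave face, should be attacked by external hydride from the open convex face, giving the 1,3-syn diol with the C6 hydroxyl on the side of the C4 hydroxyl.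

Step 15
Reactants: 21 (3R,3aS,4R,8aS)-6,8a-dimethyl-3-(propan-2-yl)-1,2,3,3a,4,5,8,8a-octahydroazulene-3,4-diol; 22 4-{[tert-butyl(dimethyl)silyl]oxy}benzoic acid
Product: 23 (3R,3aS,4R,8aS)-3-hydroxy-6,8a-dimethyl-3-(propan-2-yl)-1,2,3,3a,4,5,8,8a-octahydroazulen-4-yl 4-{[tert-butyl(dimethyl)silyl]oxy}benzoate
Conditions: DCC (1.5 equiv), DMAP (0.3 equiv), CH2Cl2, 0 °C → rt
Reagents that add atoms: none
Why: Steglich esterification should acylate the secondary C6 hydroxyl only; the tertiary C4 hydroxyl is too hindered to react and no stereocentre is affected.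

Step 16
Reactants: 23 (3R,3aS,4R,8aS)-3-hydroxy-6,8a-dimethyl-3-(propan-2-yl)-1,2,3,3a,4,5,8,8a-octahydroazulen-4-yl 4-{[tert-butyl(dimethyl)silyl]oxy}benzoate
Product: 24 (3R,3aS,4R,6R,7S,8aS)-6,7-epoxy-3-hydroxy-6,8a-dimethyl-3-(propan-2-yl)decahydroazulen-4-yl 4-{[tert-butyl(dimethyl)silyl]oxy}benzoate
Conditions: m-CPBA (1.1 equiv), NaHCO3 (3 equiv), CH2Cl2, 0 °C
Reagents that add atoms: 3-chloroperoxybenzoic acid, OOC(=O)c1cccc(Cl)c1
Why: Prilezhaev epoxidation of the only alkene: on the cis-fused bicycle the peracid should approach the convex face, which carries only the C1 methyl, because the other face is covered by the cyclopentane carbons and the C6 aroyloxy group; the epoxide oxygen then lies anti to both C–O substituents as in the target, and bicarbonate protects the tertiary epoxide from acid.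

Step 17
Reactants: 24 (3R,3aS,4R,6R,7S,8aS)-6,7-epoxy-3-hydroxy-6,8a-dimethyl-3-(propan-2-yl)decahydroazulen-4-yl 4-{[tert-butyl(dimethyl)silyl]oxy}benzoate
Product: 25 (3R,3aS,4R,6R,7S,8aS)-6,7-epoxy-3-hydroxy-6,8a-dimethyl-3-(propan-2-yl)decahydroazulen-4-yl 4-hydroxybenzoate
Conditions: TBAF (1.1 equiv), AcOH (1.1 equiv), THF, 0 °C
Reagents that add atoms: none
Why: Fluoride desilylation of the aryl silyl ether under buffered conditions should be fast and should leave the benzoate, the epoxide and the tertiary alcohol untouched.

## Compound list

1 | (R)-limonene, (4R)-1-methyl-4-(prop-1-en-2-yl)cyclohex-1-ene | CC1=CC[C@@H](CC1)C(C)=C | starting material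
2 | (4R)-1-methyl-4-(propan-2-yl)cyclohex-1-ene | CC1=CC[C@@H](CC1)C(C)C | intermediate
3 | (4R)-1-methyl-4-(propan-2-yl)-7,8,9-trioxabicyclo[4.2.1]nonane (secondary ozonide, both acetal configurations) | CC12CC[C@@H](C(C)C)CC(OO1)O2 | intermediate (not isolated)
4 | (3R)-6-oxo-3-(propan-2-yl)heptanal | CC(=O)CC[C@H](CC=O)C(C)C | intermediate
5 | (5S)-2-methyl-5-(propan-2-yl)cyclopent-1-ene-1-carbaldehyde | CC(C)[C@@H]1CCC(C)=C1C=O | intermediate
6 | 3-bromoprop-1-yne (propargyl bromide) | BrCC#C | starting material
7 | bromo(propa-1,2-dien-1-yl)zinc | C=C=C[Zn]Br | intermediate (not isolated)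
8 | 1-[(5S)-2-methyl-5-(propan-2-yl)cyclopent-1-en-1-yl]but-3-yn-1-ol (both carbinol epimers) | CC(C)[C@@H]1CCC(C)=C1C(O)CC#C | intermediate
9 | [(1E)-4-[(dimethylalumanyl)oxy]-2-methyl-4-[(5S)-2-methyl-5-(propan-2-yl)cyclopent-1-en-1-yl]but-1-en-1-yl](dimethyl)alumane | CC(C)[C@@H]1CCC(C)=C1C(O[Al](C)C)C/C(C)=C/[Al](C)C | intermediate (not isolated)
10 | (2E)-3-methyl-5-[(5S)-2-methyl-5-(propan-2-yl)cyclopent-1-en-1-yl]pent-2-ene-1,5-diol (both carbinol epimers) | CC(C)[C@@H]1CCC(C)=C1C(O)C/C(C)=C/CO | intermediate
11 | diethyl (2E)-5-hydroxy-3-methyl-5-[(5S)-2-methyl-5-(propan-2-yl)cyclopent-1-en-1-yl]pent-2-en-1-yl phosphate | CC(C)[C@@H]1CCC(C)=C1C(O)C/C(C)=C/COP(=O)(OCC)OCC | intermediate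
12 | 2-[dimethyl(phenyl)silyl]-4,4,5,5-tetramethyl-1,3,2-dioxaborolane | CC1(C)OB(OC1(C)C)[Si](C)(C)c1ccccc1 | starting material
13 | 3-[dimethyl(phenyl)silyl]-3-methyl-1-[(5S)-2-methyl-5-(propan-2-yl)cyclopent-1-en-1-yl]pent-4-en-1-ol (epimers at the carbinol and silyl carbons) | CC(C)[C@@H]1CCC(C)=C1C(O)CC(C)([Si](C)(C)c1ccccc1)C=C | intermediate
14 | 3-[dimethyl(phenyl)silyl]-3-methyl-1-[(5S)-2-methyl-5-(propan-2-yl)cyclopent-1-en-1-yl]pent-4-en-1-one (both epimers at the silyl carbon) | CC(C)[C@@H]1CCC(C)=C1C(=O)CC(C)([Si](C)(C)c1ccccc1)C=C | intermediate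
15 | {[(3S,8aS)-6,8a-dimethyl-3-(propan-2-yl)-1,2,3,5,8,8a-hexahydroazulen-4-yl]oxy}(dimethyl)phenylsilane | CC(C)[C@@H]1CC[C@@]2(C)CC=C(C)CC(O[Si](C)(C)c3ccccc3)=C12 | intermediate
16 | (8aS)-6,8a-dimethyl-3-(propan-2-yl)-1,2,8,8a-tetrahydroazulen-4(5H)-one | CC(C)C1=C2C(=O)CC(C)=CC[C@]2(C)CC1 | intermediate
17 | (4R,8aS)-6,8a-dimethyl-3-(propan-2-yl)-1,2,4,5,8,8a-hexahydroazulen-4-ol | CC(C)C1=C2[C@H](O)CC(C)=CC[C@]2(C)CC1 | intermediate
18 | (3R,3aS,4R,8aS)-3,3a-epoxy-6,8a-dimethyl-3-(propan-2-yl)-1,2,3,3a,4,5,8,8a-octahydroazulen-4-ol | CC(C)[C@]12CC[C@@]3(C)CC=C(C)C[C@@H](O)[C@]13O2 | intermediate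
19 | (3R,3aR,8aS)-3-hydroxy-6,8a-dimethyl-3-(propan-2-yl)-2,3,3a,5,8,8a-hexahydroazulen-4(1H)-one | CC(C)[C@]1(O)CC[C@@]2(C)CC=C(C)CC(=O)[C@H]21 | intermediate
20 | (3R,3aR,8aS)-3-[(diethylboranyl)oxy]-6,8a-dimethyl-3-(propan-2-yl)-2,3,3a,5,8,8a-hexahydroazulen-4(1H)-one (boron chelated by the ketone oxygen) | CC(C)[C@]1(OB(CC)CC)CC[C@@]2(C)CC=C(C)CC(=O)[C@H]21 | intermediate (not isolated)
21 | (3R,3aS,4R,8aS)-6,8a-dimethyl-3-(propan-2-yl)-1,2,3,3a,4,5,8,8a-octahydroazulene-3,4-diol | CC(C)[C@]1(O)CC[C@@]2(C)CC=C(C)C[C@@H](O)[C@H]21 | intermediate
22 | 4-{[tert-butyl(dimethyl)silyl]oxy}benzoic acid | CC(C)(C)[Si](C)(C)Oc1ccc(cc1)C(O)=O | starting material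
23 | (3R,3aS,4R,8aS)-3-hydroxy-6,8a-dimethyl-3-(propan-2-yl)-1,2,3,3a,4,5,8,8a-octahydroazulen-4-yl 4-{[tert-butyl(dimethyl)silyl]oxy}benzoate | CC(C)[C@]1(O)CC[C@@]2(C)CC=C(C)C[C@@H](OC(=O)c3ccc(O[Si](C)(C)C(C)(C)C)cc3)[C@H]21 | intermediate
24 | (3R,3aS,4R,6R,7S,8aS)-6,7-epoxy-3-hydroxy-6,8a-dimethyl-3-(propan-2-yl)decahydroazulen-4-yl 4-{[tert-butyl(dimethyl)silyl]oxy}benzoate | CC(C)[C@]1(O)CC[C@@]2(C)C[C@@H]3O[C@]3(C)C[C@@H](OC(=O)c3ccc(O[Si](C)(C)C(C)(C)C)cc3)[C@H]21 | intermediate
25 | (3R,3aS,4R,6R,7S,8aS)-6,7-epoxy-3-hydroxy-6,8a-dimethyl-3-(propan-2-yl)decahydroazulen-4-yl 4-hydroxybenzoate | CC(C)[C@]1(O)CC[C@@]2(C)C[C@@H]3O[C@]3(C)C[C@@H](OC(=O)c3ccc(O)cc3)[C@H]21 | target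

## Step count and least certain steps

Total step count: 17. Longest linear sequence: 17 steps (1 → 25); 6, 12 and 22 enter as purchased reagents.

**Step 9 (key step).** The most likely failures are loss of the allylsilane by protodesilylation before the hindered, twisted enone is engaged, and stalling of the silyl transfer so that the catalyst does not turn over. Poor facial selectivity at C1 is the second concern, because the controlling isopropyl group sits one carbon away from the reacting centre. The fallback sets out from 14 and rejoins at 16. Compound 14 is cyclised with stoichiometric TiCl4 in CH2Cl2 at −78 °C to the trichlorotitanium enolate F1. This is trapped in the same flask with PhSeCl as the C5 phenylselenide F2; selenium should enter anti to the isopropyl group and therefore cis to the C4 hydrogen. Oxidation with H2O2 and pyridine at 0 °C gives the selenoxide F3, whose syn elimination can only use the C4 hydrogen and should deliver 16. This path replaces catalytic silyl transfer by stoichiometric Lewis acid with chalcogen trapping, and it bypasses 15 and step 10.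

**Step 13.** The most likely failures are ionisation of the fully substituted epoxide at C4 instead of C5, followed by elimination or migration of a C5 substituent; migration of C7 instead of hydrogen if the seven-membered ring reacts from a twisted conformer; and Lewis-acid dehydration of the tertiary aldol.

**Step 16.** The most likely failures are poor facial selectivity if the free C4 hydroxyl steers the peracid to the concave face by hydrogen bonding, and acid-induced transannular opening of the new epoxide by that hydroxyl. The fallback sets out from 23 and rejoins at 24. NBS in aqueous THF at 0 °C forms the bromohydrin F4, with bromine on the face the electrophile prefers and water entering at the tertiary C8 from the other side. DBU in MeCN then closes the epoxide by displacement of bromide at C9 with inversion. The oxygen therefore ends on the face opposite to the one the electrophile chose, which corrects a concave-face preference.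

**Step 10.** The most likely failures are slow formation or slow β-hydride elimination of the palladium enolate at the fully substituted C5, and competing desilylation to the ketone, whose enolisation would then go to C7. The fallback sets out from 15 and rejoins at 16. MeLi in THF (0 °C, then −78 °C) cleaves the O–Si bond of 15 to the regiodefined lithium enolate F5. This reacts at −78 °C with N-tert-butylbenzenesulfinimidoyl chloride; the sulfur adduct eliminates as it forms (syn, through the C4 hydrogen) and should give 16 without a transition metal.

## Further compounds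

F1 | step 9 | trichloro{[(3S,8aS)-6,8a-dimethyl-3-(propan-2-yl)-1,2,3,5,8,8a-hexahydroazulen-4-yl]oxy}titanium | CC(C)[C@@H]1CC[C@@]2(C)CC=C(C)CC(O[Ti](Cl)(Cl)Cl)=C12
F2 | step 9 | (3S,3aS,8aS)-6,8a-dimethyl-3a-(phenylselanyl)-3-(propan-2-yl)-2,3,3a,5,8,8a-hexahydroazulen-4(1H)-one | CC(C)[C@@H]1CC[C@@]2(C)CC=C(C)CC(=O)[C@]12[Se]c1ccccc1
F3 | step 9 | (3S,3aS,8aS)-3a-(benzeneseleninyl)-6,8a-dimethyl-3-(propan-2-yl)-2,3,3a,5,8,8a-hexahydroazulen-4(1H)-one | CC(C)[C@@H]1CC[C@@]2(C)CC=C(C)CC(=O)[C@]12[Se](=O)c1ccccc1
F4 | step 16 | (3R,3aS,4R,6R,7R,8aS)-7-bromo-3,6-dihydroxy-6,8a-dimethyl-3-(propan-2-yl)decahydroazulen-4-yl 4-{[tert-butyl(dimethyl)silyl]oxy}benzoate | CC(C)[C@]1(O)CC[C@@]2(C)C[C@@H](Br)[C@](C)(O)C[C@@H](OC(=O)c3ccc(O[Si](C)(C)C(C)(C)C)cc3)[C@H]21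
F5 | step 10 | lithium (3S,8aS)-6,8a-dimethyl-3-(propan-2-yl)-1,2,3,5,8,8a-hexahydroazulen-4-olate | CC(C)[C@@H]1CC[C@@]2(C)CC=C(C)CC(O[Li])=C12
A1 | alternative 1 | triethyl({1-[(2S,3R)-3-[(3Z,5E)-3-methylhepta-3,5-dien-1-yl]-3-(propan-2-yl)oxiran-2-yl]ethenyl}oxy)silane | C=C(O[Si](CC)(CC)CC)[C@H]1O[C@@]1(C(C)C)CC/C(C)=C\C=C\C
A2 | alternative 1 | (3R,3aR,6R,8aS)-6,8a-dimethyl-3-(propan-2-yl)-3-[(triethylsilyl)oxy]-2,3,3a,5,6,8a-hexahydroazulen-4(1H)-one | CC(C)[C@]1(O[Si](CC)(CC)CC)CC[C@@]2(C)C=C[C@H](C)CC(=O)[C@H]21
A3 | alternative 2 | 6-methyl-3-(4-methyl-3-oxopentyl)cyclohepta-2,5-dien-1-one | CC(C)C(=O)CCC1=CC(=O)CC(C)=CC1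
A4 | alternative 2 | (3R,3aR,8aS)-3-hydroxy-6,8a-dimethyl-3-(propan-2-yl)-2,3,3a,5,8,8a-hexahydroazulen-4(1H)-one | CC(C)[C@]1(O)CC[C@@]2(C)CC=C(C)CC(=O)[C@H]21
A5 | alternative 3 | (2E,6E)-farnesyl diphosphate | CC(C)=CCC/C(C)=C/CC/C(C)=C/COP(O)(=O)OP(O)(O)=O
A6 | alternative 3 | (3R,3aR,8aS)-6,8a-dimethyl-3-(propan-2-yl)-1,2,3,3a,4,5,8,8a-octahydroazulen-3-ol | CC(C)[C@]1(O)CC[C@@]2(C)CC=C(C)CC[C@H]21
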